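A small charge showed me the point first: the winter run, with 10 mM of substrate, levelled off near 82.6% substrate and 15.3% target. You asked for a quick number, and your hunch was that a warmer flask gives more target in the same 4.0 d. I reckoned otherwise, by following one partner molecule through its forks.

| flask | substrate | partner | temperature | remark | time |
|---|---|---|---|---|---|
| winter | 10 mM | 0.60 equiv | −2 °C | run made earlier |  |
| dusk | 40 mM | 0.60 equiv | 14 °C | run made earlier |  |
| dawn | 20 mM | 1.2 equiv | −2 °C | run made earlier |  |
| violet | 20 mM | 0.600 equiv | 5 °C |  | 4.0 d |
| red | 20 mM | 0.600 equiv | −10 °C |  | 4.0 d |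
| grey | 20 mM | 0.600 equiv | 20 °C |  | 4.0 d |

- winter (time / d: target / %, substrate / %): 0.208: 11.0, 86.5; 0.625: 15.5, 84.9; 1.04: 15.6, 82.7; 1.67: 14.2, 84.9; 2.50: 13.6, 81.5; 3.00: 15.3, 82.6
- dusk (time / h: target / %, substrate / %): 4.00: 30.2, 65.8; 6.00: 28.2, 67.2; 10.0: 26.2, 68.3; 20.0: 18.1, 67.2; 30.0: 16.2, 68.0; 50.0: 13.1, 67.2
- dawn (time / d: target / %, substrate / %): 0.250: 38.1, 62.5; 0.833: 35.1, 56.0; 1.67: 31.0, 55.9; 2.50: 25.8, 55.0; 3.00: 25.1, 55.5

(each reading ± 1 percentage point)

- the numbers in the tables scatter with a standard deviation of 1 percentage point

1. the flask with the highest amount of target, in percent of the substrate charged ("all alike" if they lie within 1.5 percentage points) (violet / red / grey / all alike)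
2. final target, as a percentage of the substrate charged, in violet
3. final target, as a percentage of the substrate charged, in red
4. final target, as a percentage of the substrate charged, in grey

1. At the first fork a partner joins a substrate, and I supposed that a target can also fall apart again. In the dusk run the target dropped from 30.2% to 13.1% while the substrate stayed near 67.2%, so the lost target did not return as substrate and left a gap in the substrate balance.

2. At the second fork I supposed that a target takes one more partner, so each unit of gap cost two partners. That left 11.2 mM of free partner at the last dawn reading and 4.05 mM at the last winter reading.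

3. If the first fork stands in balance, target divided by substrate times free partner should match in these two runs at −2 °C, despite their different charges. I read 0.0403 mM⁻¹ in dawn and 0.0457 mM⁻¹ in winter. The first dusk reading, at 14 °C, gave 0.0526 mM⁻¹, which is higher than either.

4. I started from the dawn value, the lower of the two at −2 °C, and carried the change per degree between dawn and dusk down to −10 °C. That gave the holding quotient, an apparent association constant, for red: 0.0353 mM⁻¹.

5. With no gap, this quotient and the charges gave my estimate of target in red: 4.28 mM, or 21.4% of the substrate.

6. The gap grew faster in the dusk run at 14 °C, reaching 7.88 mM by 50.0 h, than in dawn at −2 °C, which reached 3.88 mM by 3.00 d, though these two runs differ in their substrate charge as well. I took that as a warning against warmth and committed to red as the highest flask, somewhat under that estimate.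

The forecast, which held that “the partner must be destroying itself”, differed from me on the cause but also named red, with 14.3% in violet, 19.6% in red and 9.7% in grey.

The flasks gave 13.9% in violet, 19.0% in red and 6.71% in grey, so red stood highest.

    substrate + partner ⇌ target (K = 47.0 M⁻¹, k = 17.0 M⁻¹ h⁻¹, Ea = 53.0 kJ mol⁻¹, ΔH = 9.00 kJ mol⁻¹)
    partner + target → over-reaction product (k = 1.37 M⁻¹ h⁻¹, Ea = 61.0 kJ mol⁻¹)
    (constants at 5 °C)

In red at 4.00 d, 76.9% of the substrate and 54.7% of the partner remained, and the holding quotient times these two amounts came to 17.8% of the substrate, against 19.0% found. The neighbour of red charged with 2.40 equiv of partner ended with 31.4% of its substrate and 55.8% of its partner. The same product gave 29.7% there, and that flask held 31.0% target beside 37.6% over-reaction product.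

The earlier runs and the new flask are calculated with made-up constants; noise was put on by code.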